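**Plan**

1. Numbering as in a chromene: O1, C2–C4, C4a, C5–C8, C8a; ring A is the carbocycle C4a–C8a, ring B the enolised trione on C2. The retrosynthesis cuts C2–ring B (acetal substitution by syncarpic acid), then C5–C6 of ring A, the C(=O)–CMe2 bond (intramolecular Claisen), then O1–C2 and C3–C4 (amine-catalysed Michael addition/hemiacetalisation), then C4–C4a (Knoevenagel), then C4a–C8a (acylation by dimethylketene dimer with cleavage of its four-membered ring).
2. Forward order: seco ring A (keto ester 4) → alkylidene 6 → pyran ring with C3 and C4 (8) → acetal 9 → ring A closed (10) → ring B attached at C2 (12). Ring A is thus the four-membered ring of dimethylketene dimer enlarged by the two carbons of methyl acetate: C6 is cut from C8a in step 1 and joined to C5 in step 5.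
3. Enabling feature: C6 and C8 are both quaternary (gem-dimethyl), so seco ring A has a single enolisable C–H, the isopropyl methine that becomes C6. C4a is the sp2 enol-ether carbon of the pyran, so it carries no acidic hydrogen and its double bond to C8a holds ester C5 and the keto chain cis.
4. The seco alkylidene 6 is a tamer heterodiene than an alkylidene syncarpic trione, which is prone to uncatalysed, racemic self-dimerisation; this is what should allow catalyst control.
5. Stereochemistry: C3 and C4 come from the (R)-diphenylprolinol silyl ether catalyst in step 3 (enamine face and syn topicity); C2 is set under thermodynamic control in step 6.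

Key step: step 5

Assumption: syncarpic acid (11) is taken as a purchasable building block; compounds 8–10 are carried as anomer mixtures at C2, which is harmless because C2 is set anew in step 6.

**Step 1**
Reactants: 2 methyl acetate; 1 2,2,4,4-tetramethylcyclobutane-1,3-dione (dimethylketene dimer)
Product: 4 methyl 4,4,6-trimethyl-3,5-dioxoheptanoate, via cyclobutanol aldol adduct 3 (not isolated)
Conditions: 2, LiN(iPr)2 (1.1 equiv), THF, −78 °C; then 1, −78 → 0 °C; 1 M HCl
Reagents that add atoms: none
Why: Addition of the lithium ester enolate to the strained, non-enolisable dione and retro-Claisen opening of the cyclobutanolate (the usual nucleophilic ring cleavage of this dimer, here with a carbon nucleophile) is driven by strain release, and the ketone enolate set free is quenched internally by the far more acidic β-keto ester C–H, so the open-chain keto ester should survive.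

**Step 2**
Reactants: 4 methyl 4,4,6-trimethyl-3,5-dioxoheptanoate; 5 3-methylbutanal
Product: 6 methyl 2-(3-methylbutylidene)-4,4,6-trimethyl-3,5-dioxoheptanoate (E/Z mixture)
Conditions: piperidine (10 mol%), AcOH (10 mol%), 4 Å molecular sieves, CH2Cl2, 0 °C → rt
Reagents that add atoms: none
Why: Knoevenagel condensation of the only active methylene group of the β-keto ester with an aliphatic aldehyde should give the alkylidene, whose double-bond geometry is irrelevant because it is lost in step 3.

**Step 3**
Reactants: 6 methyl 2-(3-methylbutylidene)-4,4,6-trimethyl-3,5-dioxoheptanoate; 5 3-methylbutanal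
Product: 8 methyl (3S,4S)-6-(2,4-dimethyl-3-oxopentan-2-yl)-2-hydroxy-4-(2-methylpropyl)-3-(propan-2-yl)-3,4-dihydro-2H-pyran-5-carboxylate (anomer mixture), via open-chain Michael adduct 7 (not isolated)
Conditions: (R)-α,α-diphenylprolinol trimethylsilyl ether (15 mol%), PhCO2H (15 mol%), toluene, 0 °C → rt
Reagents that add atoms: none
Why: Enamine-catalysed Michael addition of the aldehyde to the alkylidene 1,3-dicarbonyl followed by hemiacetalisation (a formal inverse-demand oxa-Diels–Alder reaction) should build the pyran; the CPh2OSiMe3 group of the (R)-catalyst shields one enamine face, setting C3 as S, and the open synclinal transition state gives the syn adduct (isopropyl and isobutyl trans on the ring), setting C4 as S, while both alkene isomers of 6 converge because C4a becomes sp2 again.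

**Step 4**
Reactants: 8 the lactol from step 3
Product: 9 methyl (3S,4S)-6-(2,4-dimethyl-3-oxopentan-2-yl)-2-methoxy-4-(2-methylpropyl)-3-(propan-2-yl)-3,4-dihydro-2H-pyran-5-carboxylate (anomer mixture)
Conditions: MeOH, camphorsulfonic acid (5 mol%), 3 Å molecular sieves, rt
Reagents that add atoms: methanol (CO)
Why: Fischer-type acetalisation of the lactol under mild acid should cap C2 as a base-stable methyl acetal without touching the push-pull enol ether, so that a strong amide base can be used next.

**Step 5**
Reactants: 9 the methyl acetal from step 4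
Product: 10 (3S,4S)-2-methoxy-6,6,8,8-tetramethyl-4-(2-methylpropyl)-3-(propan-2-yl)-3,4-dihydro-2H-chromene-5,7(6H,8H)-dione (anomer mixture)
Conditions: LiN(iPr)2 (1.3 equiv), THF, −78 → 0 °C; AcOH, −78 °C
Reagents that add atoms: none
Why: LiN(iPr)2 removes the only enolisable hydrogen of 9, the isopropyl methine next to the side-chain ketone, and the tetrasubstituted lithium enolate attacks the ester carbonyl on C4a; collapse of the tetrahedral intermediate expels methoxide and leaves the C5–C6 bond, an intramolecular Claisen (Dieckmann-type) condensation. The closest known reaction is the base-induced cyclisation of δ-keto esters to cyclohexane-1,3-diones, and the same hindered Me2C enolate closes the same ring in the known methoxide-catalysed conversion of dimethylketene dimer into hexamethylcyclohexane-1,3,5-trione. Ring A closes in the 6-(enolendo)-exo-trig mode. No stereocentre is formed; C3 and C4 carry no acidic hydrogen and C2 is an acetal, so the existing centres should stay untouched. The step needs C- over O-acylation and survival of the non-enolisable β-diketone: the C4a=C8a double bond of the pyran holds ester and keto chain cis and leaves C4a without a hydrogen (no internal proton quench), the gem-dimethyl group at C8 favours the folded rotamer, and O-acylation gives an enol lactone that methoxide reopens, so the carbocycle should accumulate. A cold acetic acid quench removes lithium methoxide before it can attack the product in a retro-Claisen sense.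

**Step 6**
Reactants: 10 the chromenedione acetal from step 5; 11 syncarpic acid (2,2,4,4-tetramethylcyclohexane-1,3,5-trione)
Product: 12 ericifolione, (2R,3S,4S)-2-(2-hydroxy-3,3,5,5-tetramethyl-4,6-dioxocyclohex-1-en-1-yl)-6,6,8,8-tetramethyl-4-(2-methylpropyl)-3-(propan-2-yl)-3,4-dihydro-2H-chromene-5,7(6H,8H)-dione
Conditions: Sc(OTf)3 (10 mol%), CH2Cl2, 0 °C → rt
Reagents that add atoms: none
Why: Lewis-acid ionisation of the acetal and C-alkylation of the enolised cyclic trione by the oxocarbenium ion (a known reaction of cyclic 1,3-diones with acetals) should form the C2–ring B bond; because the C2–O1 bond can reopen reversibly under acid, C2 should settle under thermodynamic control as R, with ring B equatorial and cis to the C3 isopropyl group on a half-chair whose C4 isobutyl group is pseudoaxial (away from the C5 carbonyl) and trans-diaxial to isopropyl.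

**Compound list**

1 | 2,2,4,4-tetramethylcyclobutane-1,3-dione (dimethylketene dimer) | CC1(C)C(=O)C(C)(C)C1=O | starting material
2 | methyl acetate | COC(C)=O | starting material
3 | methyl 2-(1-hydroxy-2,2,4,4-tetramethyl-3-oxocyclobutyl)acetate (present as its lithium alkoxide) | COC(=O)CC1(O)C(C)(C)C(=O)C1(C)C | intermediate
4 | methyl 4,4,6-trimethyl-3,5-dioxoheptanoate | COC(=O)CC(=O)C(C)(C)C(=O)C(C)C | intermediate
5 | 3-methylbutanal | CC(C)CC=O | starting material
6 | methyl 2-(3-methylbutylidene)-4,4,6-trimethyl-3,5-dioxoheptanoate (E/Z mixture) | COC(=O)C(=CCC(C)C)C(=O)C(C)(C)C(=O)C(C)C | intermediate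
7 | methyl 2-[(4S,5S)-5-formyl-2,6-dimethylheptan-4-yl]-4,4,6-trimethyl-3,5-dioxoheptanoate (open-chain Michael adduct) | O=C[C@@H](C(C)C)[C@H](CC(C)C)C(C(=O)OC)C(=O)C(C)(C)C(=O)C(C)C | intermediate
8 | methyl (3S,4S)-6-(2,4-dimethyl-3-oxopentan-2-yl)-2-hydroxy-4-(2-methylpropyl)-3-(propan-2-yl)-3,4-dihydro-2H-pyran-5-carboxylate (anomer mixture) | CC(C)C[C@@H]1C(C(=O)OC)=C(OC(O)[C@H]1C(C)C)C(C)(C)C(=O)C(C)C | intermediate
9 | methyl (3S,4S)-6-(2,4-dimethyl-3-oxopentan-2-yl)-2-methoxy-4-(2-methylpropyl)-3-(propan-2-yl)-3,4-dihydro-2H-pyran-5-carboxylate (anomer mixture) | CC(C)C[C@@H]1C(C(=O)OC)=C(OC(OC)[C@H]1C(C)C)C(C)(C)C(=O)C(C)C | intermediate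
10 | (3S,4S)-2-methoxy-6,6,8,8-tetramethyl-4-(2-methylpropyl)-3-(propan-2-yl)-3,4-dihydro-2H-chromene-5,7(6H,8H)-dione (anomer mixture) | CC(C)C[C@@H]1C2=C(OC(OC)[C@H]1C(C)C)C(C)(C)C(=O)C(C)(C)C2=O | intermediate
11 | syncarpic acid (2,2,4,4-tetramethylcyclohexane-1,3,5-trione) | CC1(C)C(=O)CC(=O)C(C)(C)C1=O | starting material
12 | ericifolione, (2R,3S,4S)-2-(2-hydroxy-3,3,5,5-tetramethyl-4,6-dioxocyclohex-1-en-1-yl)-6,6,8,8-tetramethyl-4-(2-methylpropyl)-3-(propan-2-yl)-3,4-dihydro-2H-chromene-5,7(6H,8H)-dione | CC(C)C[C@@H]1C2=C(O[C@@H](C3=C(O)C(C)(C)C(=O)C(C)(C)C3=O)[C@H]1C(C)C)C(C)(C)C(=O)C(C)(C)C2=O | target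

**Step count**

Total step count: 6. Longest linear sequence: 6 steps (1 → 4 → 6 → 8 → 9 → 10 → 12).

**Steps most likely to fail**

Step 3. The enamine may add only sluggishly to the bulky trisubstituted alkylidene, the amine may deconjugate 6 to its β,γ-isomer, or the unequal acyl groups on C4a may erode facial and syn selectivity. The fallback sets out from 5 and comes back at 9. Knoevenagel condensation of 5 with dimethyl malonate (piperidine, AcOH) should give dimethyl 2-(3-methylbutylidene)propanedioate F1, a symmetrical acceptor of a class established for this catalysis. Addition of 5 under the same (R)-diphenylprolinol silyl ether catalyst should give dimethyl 2-[(4S,5S)-5-formyl-2,6-dimethylheptan-4-yl]propanedioate F2. Acetalisation (MeOH, camphorsulfonic acid) should give dimethyl 2-[(4S,5S)-5-(dimethoxymethyl)-2,6-dimethylheptan-4-yl]propanedioate F3, and Krapcho demethoxycarbonylation (LiCl, wet DMSO, 150 °C) should give methyl (3R,4S)-4-(dimethoxymethyl)-5-methyl-3-(2-methylpropyl)hexanoate F4. Its lithium enolate (LiN(iPr)2, THF, −78 °C) is acylated by 1 with ring cleavage, as in step 1, to methyl 2-[(4S,5S)-5-(dimethoxymethyl)-2,6-dimethylheptan-4-yl]-4,4,6-trimethyl-3,5-dioxoheptanoate F5. Camphorsulfonic acid in MeOH then closes the enol acetal and returns 9.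

Step 5. The hindered enolate may acylate on oxygen to an enol lactone that does not revert, enolisation may be incomplete, or lithium methoxide may cleave the product by a retro-Claisen reaction. The fallback sets out from 9 and comes back at 10, making the same C5–C6 bond by aldol addition. iBu2AlH (CH2Cl2, −78 °C) should reduce ester and ketone to 2-[(3S,4S)-5-(hydroxymethyl)-2-methoxy-4-(2-methylpropyl)-3-(propan-2-yl)-3,4-dihydro-2H-pyran-6-yl]-2,4-dimethylpentan-3-ol F6. Dess–Martin periodinane should give (3S,4S)-6-(2,4-dimethyl-3-oxopentan-2-yl)-2-methoxy-4-(2-methylpropyl)-3-(propan-2-yl)-3,4-dihydro-2H-pyran-5-carbaldehyde F7. LiN(SiMe3)2 (THF, −78 °C) should bring about an intramolecular aldol addition, in which O-attack is only a reversible hemiacetal formation, to (3S,4S)-5-hydroxy-2-methoxy-6,6,8,8-tetramethyl-4-(2-methylpropyl)-3-(propan-2-yl)-3,4,5,6-tetrahydro-2H-chromen-7(8H)-one F8. A second Dess–Martin oxidation returns 10.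

Step 6. Ionisation of the acetal may be slow because O1 is part of a vinylogous ester, the oxocarbenium ion may lose a proton from C3 (enol ether formation) and so erode that centre, or C2 may not equilibrate fully. The fallback sets out from 10 and comes back at 12, replacing the oxocarbenium substitution by a condensation. Mild aqueous acid (AcOH, THF, water) should give the lactol (3S,4S)-2-hydroxy-6,6,8,8-tetramethyl-4-(2-methylpropyl)-3-(propan-2-yl)-3,4-dihydro-2H-chromene-5,7(6H,8H)-dione F9. Warming F9 with 11 in aqueous ethanol without added amine should give, by Knoevenagel condensation of the ring-opened aldehyde, the alkylidene trione 2-[(2R,3S)-3-(2-hydroxy-3,3,5,5-tetramethyl-4,6-dioxocyclohex-1-en-1-yl)-5-methyl-2-(propan-2-yl)hexylidene]-4,4,6,6-tetramethylcyclohexane-1,3,5-trione F10. This is not isolated; it should close by reversible intramolecular oxa-Michael addition (6-exo-trig) to 12 under thermodynamic control at C2.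

**Further compounds**

F1 | step 3 | dimethyl 2-(3-methylbutylidene)propanedioate | COC(=O)C(=CCC(C)C)C(=O)OC
F2 | step 3 | dimethyl 2-[(4S,5S)-5-formyl-2,6-dimethylheptan-4-yl]propanedioate | O=C[C@@H](C(C)C)[C@H](CC(C)C)C(C(=O)OC)C(=O)OC
F3 | step 3 | dimethyl 2-[(4S,5S)-5-(dimethoxymethyl)-2,6-dimethylheptan-4-yl]propanedioate | COC(OC)[C@@H](C(C)C)[C@H](CC(C)C)C(C(=O)OC)C(=O)OC
F4 | step 3 | methyl (3R,4S)-4-(dimethoxymethyl)-5-methyl-3-(2-methylpropyl)hexanoate | COC(OC)[C@@H](C(C)C)[C@H](CC(C)C)CC(=O)OC
F5 | step 3 | methyl 2-[(4S,5S)-5-(dimethoxymethyl)-2,6-dimethylheptan-4-yl]-4,4,6-trimethyl-3,5-dioxoheptanoate | COC(OC)[C@@H](C(C)C)[C@H](CC(C)C)C(C(=O)OC)C(=O)C(C)(C)C(=O)C(C)C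
F6 | step 5 | 2-[(3S,4S)-5-(hydroxymethyl)-2-methoxy-4-(2-methylpropyl)-3-(propan-2-yl)-3,4-dihydro-2H-pyran-6-yl]-2,4-dimethylpentan-3-ol | CC(C)C[C@@H]1C(CO)=C(OC(OC)[C@H]1C(C)C)C(C)(C)C(O)C(C)C
F7 | step 5 | (3S,4S)-6-(2,4-dimethyl-3-oxopentan-2-yl)-2-methoxy-4-(2-methylpropyl)-3-(propan-2-yl)-3,4-dihydro-2H-pyran-5-carbaldehyde | CC(C)C[C@@H]1C(C=O)=C(OC(OC)[C@H]1C(C)C)C(C)(C)C(=O)C(C)C
F8 | step 5 | (3S,4S)-5-hydroxy-2-methoxy-6,6,8,8-tetramethyl-4-(2-methylpropyl)-3-(propan-2-yl)-3,4,5,6-tetrahydro-2H-chromen-7(8H)-one | CC(C)C[C@@H]1C2=C(OC(OC)[C@H]1C(C)C)C(C)(C)C(=O)C(C)(C)C2O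
F9 | step 6 | (3S,4S)-2-hydroxy-6,6,8,8-tetramethyl-4-(2-methylpropyl)-3-(propan-2-yl)-3,4-dihydro-2H-chromene-5,7(6H,8H)-dione | CC(C)C[C@@H]1C2=C(OC(O)[C@H]1C(C)C)C(C)(C)C(=O)C(C)(C)C2=O
F10 | step 6 | 2-[(2R,3S)-3-(2-hydroxy-3,3,5,5-tetramethyl-4,6-dioxocyclohex-1-en-1-yl)-5-methyl-2-(propan-2-yl)hexylidene]-4,4,6,6-tetramethylcyclohexane-1,3,5-trione | CC(C)C[C@H](C1=C(O)C(C)(C)C(=O)C(C)(C)C1=O)[C@H](C(C)C)C=C1C(=O)C(C)(C)C(=O)C(C)(C)C1=O
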